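The amounts in the earlier runs made sense to me once I added target and over-reaction product and looked at how fast target was lost.

| flask | solid substrate | target | temperature | remark | time |
|---|---|---|---|---|---|
| ash | 0.75 M | 0.015 M | 68 °C | run made earlier |  |
| cedar | 1.1 M | 0.015 M | 84 °C | run made earlier |  |
| maple | 1.5 M | 0.022 M | 68 °C | run made earlier |  |
| teal | 1.5 M | 0.0150 M | 60 °C |  | 6.0 min |
| grey | 1.5 M | 0.0150 M | 90 °C |  | 6.0 min |
| violet | 1.5 M | 0.0150 M |  | at 90 °C until 2.0 min, from then on at 60 °C | 6.0 min |

- ash (time / min: target / %, over-reaction product / %): 0.667: 45.2, 0.7; 1.33: 86.2, 2.0; 2.00: 98.0, 3.9; 2.50: 96.5, 4.7; 3.00: 95.6, 6.5; 4.00: 91.9, 9.2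
- cedar (time / s: target / %, over-reaction product / %): 12.0: 9.5, 1.0; 25.0: 18.4, 0.9; 40.0: 29.2, 1.6; 50.0: 35.9, 2.5; 60.0: 42.3, 2.8; 80.0: 54.6, 5.8
- maple (time / min: target / %, over-reaction product / %): 0.333: 12.1, 0; 0.833: 28.1, 0; 1.50: 49.0, 0.8; 2.50: 79.9, 3.8; 4.00: 94.0, 8.1

(readings scatter by 0.5 percentage points)

- as a solid, counted per litre of solution: solid substrate
- at the start none of the solid substrate is in solution
- what has only dissolved of solid substrate counts as not reacted

* the flask that comes out highest in share of target in all that became target or over-reaction product, or "all alike" when all lie within 1.5 percentage points (teal / grey / violet / all alike)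
* share of target in all that became target or over-reaction product, teal
* share of target in all that became target or over-reaction product, grey
* share of target in all that became target or over-reaction product, violet

1. Making. The sum of target and over-reaction product, less the target put in at the start, grew at 0.486 M min⁻¹ in ash, 0.487 M min⁻¹ in cedar and 0.493 M min⁻¹ in maple. I assumed the ash value of this steady making for teal, grey and violet, so each charge takes 3.09 min.

2. Loss rate. In ash, target fell from 98.0% to 91.9% between 2.00 min and 4.00 min, which reads as 0.0321 min⁻¹ at 68 °C. In cedar, over-reaction product against half of target times time reads as 0.159 min⁻¹ at 84 °C. That is a factor 4.96. With ln k straight in temperature, I got 0.0144 min⁻¹ at 60 °C and 0.290 min⁻¹ at 90 °C.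

3. Slowing. In violet, the loss rate starts at the hot value, and cooling slows it by a factor 20.1.

4. Accumulation. With steady making, the mean age of target at the end, the time from the average moment of its making to the end, is 4.46 min. The share of target (the selectivity) is then about exp(−k × age). My reckoning gave teal 93.8% and grey 27.4%. Violet I split into a hot and a cold batch, which gave 79.2%. Teal came out higher than the others.

5. The forecast named teal, with teal 93.9%, grey 36% and violet 82.3%, on the ground that “Over-reaction looks first-order in target”; its grey is higher than mine.

6. The flasks gave teal as highest: teal 94.2%, grey 30.3%, violet 80.6%. My grey stood 2.9 percentage points low.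

    starting material + target → 2 target (k = 435 M⁻¹ min⁻¹, Ea = 58.0 kJ mol⁻¹)
    starting material → target (k = 0.00491 min⁻¹, Ea = 114 kJ mol⁻¹)
    target → over-reaction product (k = 0.0134 min⁻¹, Ea = 101 kJ mol⁻¹)
    solid substrate ⇌ starting material, rate k4*(cs4 - [starting material]) while solid is left; crystals form when [starting material] > cs4 (solubility = 0.510 M, k = 0.964 min⁻¹)
    (constants at 60 °C)

7. In teal the share stood at 94.2% at the asked time, and in a run ten times as long it stood at 45.7%, so the length of the run is the main reason for the high share of teal.

8. In a flask like grey kept at 65 °C, the loss rate is 0.0238 min⁻¹, and the same mean age gives 89.9%. The computed share is 90.3%.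

(Readings and results come from a simulation from invented constants; the scatter is artificial.)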